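Numbering (eremophilane): ring A = C1–C5 and C10; ring B = C5–C10; C11(C13H3)–C12O2H on C7; C14H3 on C5, C15H3 on C4; angelate on the C3 oxygen.
Enabling feature: in ring B the C10 carbinol is β to the C8 ketone through C9H2 (aldol retron). C6 and C10 both sit on quaternary C5, C7 and C9 flank C8, and the C12 carboxyl is 1,4 to C6 (C12–C11–C7=C6), so the C6=C7 alkene plus the free acid equal an unzipped C6–O–C12 γ-lactone.
Last step, ring B: one-pot three-plus-three annulation of keto aldehyde 11 (electrophilic C6, C10) and silyl enol ether 15 (nucleophilic C7, then C9). C6–C7 forms first, C9–C10 closes the ring, and a temporary lactone then unzips to enone and acid.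
15 (C11 stereocentre) comes from methylglyoxal by Wittig olefination and asymmetric copper hydride 1,4-hydrosilylation.
Ring A is bought as 2,3-dimethylcyclohex-2-enone: C3 by CBS reduction, C10 by allylic oxidation, C4 by anti 1,4-hydrosilylation, C5/C6 by orthoformate alkylation, then the angelate. Ring order: A (bought), then temporary lactone and B together.

Key step: step 11

Assumption: the sense of induction of the (R)-DTBM-SEGPHOS copper hydride in step 10 is taken by analogy (the antipodal ligand is used if it proves opposite). The transient centres C6 and C7 of 16–18 are drawn without configuration because both are erased in step 11.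

Step 1
Reactants: 1 2,3-dimethylcyclohex-2-en-1-one
Product: 2 (1S)-2,3-dimethylcyclohex-2-en-1-ol
Conditions: (R)-Me-CBS (10 mol %), BH3·SMe2 (0.7 equiv), THF, −20 °C; MeOH, then aq. NH4Cl
Reagents that add atoms: none
Why: In this Corey–Bakshi–Shibata reduction the α-methylated alkene arm acts as the large group and the CH2 arm as the small one, so hydride should reach one carbonyl face and set C3 as (S), as known for 2-substituted cyclohexenones.

Step 2
Reactants: 2 (1S)-2,3-dimethylcyclohex-2-en-1-ol
Product: 3 tert-butyl{[(1S)-2,3-dimethylcyclohex-2-en-1-yl]oxy}dimethylsilane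
Conditions: TBSCl, imidazole, DMF, rt
Reagents that add atoms: tert-butyldimethylsilyl chloride, CC(C)(C)[Si](C)(C)Cl
Why: Standard silyl ether formation at oxygen leaves C3 untouched and supplies the bulky group that later directs the reduction at C4.

Step 3
Reactants: 3 tert-butyl{[(1S)-2,3-dimethylcyclohex-2-en-1-yl]oxy}dimethylsilane
Product: 4 (4S)-4-[(tert-butyldimethylsilyl)oxy]-2,3-dimethylcyclohex-2-en-1-one
Conditions: Rh2(caprolactamate)4 (1 mol %), t-BuOOH (70 % in water, 5 equiv), K2CO3 (0.5 equiv), CH2Cl2, rt
Reagents that add atoms: tert-butyl hydroperoxide, CC(C)(C)OO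
Why: Radical allylic oxidation by tert-butylperoxyl should turn the only ring CH2 next to the tetrasubstituted alkene (C10) into the ketone, since C3–H is shielded by the silyl ether and no stereocentre is touched.

Step 4
Reactants: 4 (4S)-4-[(tert-butyldimethylsilyl)oxy]-2,3-dimethylcyclohex-2-en-1-one
Product: 5 tert-butyl({(1S,2R)-2,3-dimethyl-4-[(triethylsilyl)oxy]cyclohex-3-en-1-yl}oxy)dimethylsilane
Conditions: Et3SiH (1.5 equiv), RhCl(PPh3)3 (2 mol %), THF, 50 °C
Reagents that add atoms: triethylsilane, CC[SiH](CC)CC
Why: Rhodium-catalysed 1,4-hydrosilylation fixes the enol ether regiospecifically at C10=C5, and hydride should reach C4 anti to the C3 silyloxy group (pseudoaxial because of A(1,2) strain), which places C15 cis to the C3 oxygen (C4 = R).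

Step 5
Reactants: 5 tert-butyl({(1S,2R)-2,3-dimethyl-4-[(triethylsilyl)oxy]cyclohex-3-en-1-yl}oxy)dimethylsilane
Product: 6 (2S,3R,4S)-4-[(tert-butyldimethylsilyl)oxy]-2-(dimethoxymethyl)-2,3-dimethylcyclohexan-1-one
Conditions: HC(OMe)3 (3 equiv), Me3SiOTf (10 mol %), CH2Cl2, −78 °C
Reagents that add atoms: trimethyl orthoformate, COC(OC)OC
Why: In this Mukaiyama-type alkylation the small dimethoxycarbenium ion should attack C5 axially, anti to the pseudoaxial C15 methyl, which sets the quaternary centre with C14 cis to C15 as in alkylations of 2,3-dimethylcyclohexanone enolates.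

Step 6
Reactants: 6 (2S,3R,4S)-4-[(tert-butyldimethylsilyl)oxy]-2-(dimethoxymethyl)-2,3-dimethylcyclohexan-1-one
Product: 7 (2S,3R,4S)-2-(dimethoxymethyl)-4-hydroxy-2,3-dimethylcyclohexan-1-one
Conditions: Bu4NF (1.2 equiv), THF, 0 °C to rt
Reagents that add atoms: none
Why: Fluoride desilylation frees the C3 alcohol, while the non-enolisable β-keto acetal and the stereocentres (none α to the ketone bears hydrogen) are inert.

Step 7
Reactants: 7 (2S,3R,4S)-2-(dimethoxymethyl)-4-hydroxy-2,3-dimethylcyclohexan-1-one; 8 angelic acid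
Product: 10 (1S,2R,3S)-3-(dimethoxymethyl)-2,3-dimethyl-4-oxocyclohexyl (Z)-2-methylbut-2-enoate, via mixed anhydride 9 (not isolated)
Conditions: 8, 2,4,6-Cl3C6H2COCl, Et3N, toluene, rt; then 7, 80 °C
Reagents that add atoms: 2,4,6-trichlorobenzoyl chloride, O=C(Cl)c1c(Cl)cc(Cl)cc1Cl (its atoms end in 9 only)
Why: Yamaguchi-type mixed anhydride esterification is the established way to angelates of hindered secondary alcohols without Z to E isomerisation, and C3 keeps its configuration because only the O–H bond reacts.

Step 8
Reactants: 10 (1S,2R,3S)-3-(dimethoxymethyl)-2,3-dimethyl-4-oxocyclohexyl (Z)-2-methylbut-2-enoate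
Product: 11 (1S,2R,3S)-3-formyl-2,3-dimethyl-4-oxocyclohexyl (Z)-2-methylbut-2-enoate
Conditions: CF3CO2H, H2O, CH2Cl2, 0 °C
Reagents that add atoms: water, O
Why: Acid hydrolysis of the dimethyl acetal unmasks C6 as the aldehyde, the quaternary C5 cannot epimerise, and acidic conditions avoid the retro-Claisen deformylation that base would cause.

Step 9
Reactants: 12 methylglyoxal; 13 methyl 2-(triphenyl-λ5-phosphanylidene)propanoate
Product: 14 methyl (E)-2-methyl-4-oxopent-2-enoate
Conditions: CH2Cl2, rt (12 as 40 % aqueous solution)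
Reagents that add atoms: none
Why: The stabilised ylide of this Wittig olefination should attack the aldehyde of methylglyoxal rather than its ketone and give the (E)-trisubstituted alkene.

Step 10
Reactants: 14 methyl (E)-2-methyl-4-oxopent-2-enoate
Product: 15 methyl (2R,3Z)-4-{[dimethyl(phenyl)silyl]oxy}-2-methylpent-3-enoate
Conditions: Cu(OAc)2·H2O (2 mol %), (R)-DTBM-SEGPHOS (2.2 mol %), PhMe2SiH (1.2 equiv), toluene, −20 °C; non-aqueous work-up
Reagents that add atoms: dimethyl(phenyl)silane, C[SiH](C)c1ccccc1
Why: In this copper hydride-catalysed asymmetric 1,4-hydrosilylation hydride should add to C11, the β-carbon of the better acceptor (the ketone), from the face chosen by the ligand, which sets C11 as (R) and traps the C7=C8 enolate regiospecifically as its silyl ether.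

Step 11
Reactants: 11 (1S,2R,3S)-3-formyl-2,3-dimethyl-4-oxocyclohexyl (Z)-2-methylbut-2-enoate; 15 methyl (2R,3Z)-4-{[dimethyl(phenyl)silyl]oxy}-2-methylpent-3-enoate
Product: 20 (3S,4R,5R,10S,11R)-3-angeloyloxy-10-hydroxy-8-oxoeremophil-6-en-12-oic acid, via aldol silyl ether 16 (not isolated), via bicyclic ketol 17 (not isolated), via tricyclic lactone 18 (not isolated), via silylated acid 19 (not isolated)
Conditions: Tf2NH (2 mol %), toluene, −78 °C; then LiN(SiMe3)2 (1.1 equiv), THF, −78 to 0 °C; then 1 M HCl, 0 °C
Reagents that add atoms: none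
Why: Proposed new method: the silyl triflimide formed from Tf2NH and 15 catalyses a Mukaiyama aldol addition of C7 to the aldehyde C6 with silyl transfer (16); LiN(SiMe3)2 then removes a C9 proton of the methyl ketone, the terminal enolate adds to the C10 ketone and closes ring B (17), the new C10 alkoxide takes the silyl group from the 1,3-related C6 oxygen, the freed C6 alkoxide lactonises on the C12 methyl ester (18), and the methoxide set free removes C7–H so that the ring B enolate expels the C6 carboxylate (E1cB) to give the C6=C7 enone as lithium carboxylate 19, whose tertiary silyl ether is hydrolysed in the acidic work-up. The closest known reaction types are the ketol stage of the Robinson annulation, the base-induced 1,5 oxygen-to-oxygen silyl migration of 1,3-diol monosilyl ethers and the lactone-opening elimination of the Stobbe condensation, strung together here as a formal three-plus-three annulation of a 1,3-dielectrophile (C6, C10) and a 1,3-dinucleophile (C7, C9). Ring B closes in the favoured 6-(enolendo)-exo-trig mode and the temporary lactone in the 5-exo-trig mode, whereas attack of the C9 enolate on the C12 ester would be a disfavoured 5-(enolendo)-exo-trig closure. The only lasting new stereocentre, C10, is set by ring A: the all-cis C3–O/C15/C14 array enforces the chair in which C14 and the C3 oxygen are equatorial and C15 and the C6 chain are axial (the other chair has a syn-axial C14/C3–O clash), so C9 can only enter C10 equatorially from the α face and the oxygen ends axial and cis to C14 (cis-decalin, as in Robinson ketols), while C6 and C7 are transient and need no control and C11 is flanked only by an ester or carboxylate and is not deprotonated. The step needs ring closure before loss of the C6 oxygen, because an open-chain elimination would put C5 trans to C8; this order is built in, since the C6 oxygen stays a poor silyloxy leaving group until the aldolate itself converts it into a carboxylate, and the alkene is then born inside the six-membered ring, where C5 and C8 must be cis. The single equivalent of base ends as the carboxylate, which switches off retro-aldol, dehydration at C10, epimerisation at C11 and angelate isomerisation, and enolisation at C1 is a reversible dead end that drains back through HN(SiMe3)2.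

Compound list
1 | 2,3-dimethylcyclohex-2-en-1-one | CC1=C(C)C(=O)CCC1 | starting material
2 | (1S)-2,3-dimethylcyclohex-2-en-1-ol | O[C@H]1CCCC(C)=C1C | intermediate
3 | tert-butyl{[(1S)-2,3-dimethylcyclohex-2-en-1-yl]oxy}dimethylsilane | CC(C)(C)[Si](C)(C)O[C@H]1CCCC(C)=C1C | intermediate
4 | (4S)-4-[(tert-butyldimethylsilyl)oxy]-2,3-dimethylcyclohex-2-en-1-one | CC(C)(C)[Si](C)(C)O[C@H]1CCC(=O)C(C)=C1C | intermediate
5 | tert-butyl({(1S,2R)-2,3-dimethyl-4-[(triethylsilyl)oxy]cyclohex-3-en-1-yl}oxy)dimethylsilane | CC(C)(C)[Si](C)(C)O[C@H]1CCC(O[Si](CC)(CC)CC)=C(C)[C@H]1C | intermediate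
6 | (2S,3R,4S)-4-[(tert-butyldimethylsilyl)oxy]-2-(dimethoxymethyl)-2,3-dimethylcyclohexan-1-one | CC(C)(C)[Si](C)(C)O[C@H]1CCC(=O)[C@](C)(C(OC)OC)[C@H]1C | intermediate
7 | (2S,3R,4S)-2-(dimethoxymethyl)-4-hydroxy-2,3-dimethylcyclohexan-1-one | O[C@H]1CCC(=O)[C@](C)(C(OC)OC)[C@H]1C | intermediate
8 | angelic acid, (Z)-2-methylbut-2-enoic acid | C/C=C(/C)C(=O)O | starting material
9 | angelic 2,4,6-trichlorobenzoic anhydride | C/C=C(/C)C(=O)OC(=O)c1c(Cl)cc(Cl)cc1Cl | intermediate
10 | (1S,2R,3S)-3-(dimethoxymethyl)-2,3-dimethyl-4-oxocyclohexyl (Z)-2-methylbut-2-enoate | C/C=C(/C)C(=O)O[C@H]1CCC(=O)[C@](C)(C(OC)OC)[C@H]1C | intermediate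
11 | (1S,2R,3S)-3-formyl-2,3-dimethyl-4-oxocyclohexyl (Z)-2-methylbut-2-enoate | C/C=C(/C)C(=O)O[C@H]1CCC(=O)[C@](C)(C=O)[C@H]1C | intermediate
12 | methylglyoxal | CC(=O)C=O | starting material
13 | methyl 2-(triphenyl-λ5-phosphanylidene)propanoate | COC(=O)C(C)=P(c1ccccc1)(c1ccccc1)c1ccccc1 | starting material
14 | methyl (E)-2-methyl-4-oxopent-2-enoate | COC(=O)/C(C)=C/C(C)=O | intermediate
15 | methyl (2R,3Z)-4-{[dimethyl(phenyl)silyl]oxy}-2-methylpent-3-enoate | C/C(O[Si](C)(C)c1ccccc1)=C/[C@@H](C)C(=O)OC | intermediate
16 | methyl (2R)-3-acetyl-4-[(1S,2R,3S)-3-angeloyloxy-1,2-dimethyl-6-oxocyclohexyl]-4-{[dimethyl(phenyl)silyl]oxy}-2-methylbutanoate (epimers at C6 and C7) | C/C=C(/C)C(=O)O[C@H]1CCC(=O)[C@](C)(C(O[Si](C)(C)c2ccccc2)C(C(C)=O)[C@@H](C)C(=O)OC)[C@H]1C | intermediate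
17 | methyl (3S,4R,5S,10S,11R)-3-angeloyloxy-6-{[dimethyl(phenyl)silyl]oxy}-10-hydroxy-8-oxoeremophilan-12-oate (epimers at C6 and C7) | C/C=C(/C)C(=O)O[C@H]1CC[C@]2(O)CC(=O)C([C@@H](C)C(=O)OC)C(O[Si](C)(C)c3ccccc3)[C@]2(C)[C@H]1C | intermediate
18 | (3S,4R,5S,10S,11R)-3-angeloyloxy-10-{[dimethyl(phenyl)silyl]oxy}-8-oxoeremophilan-12,6-olide (epimers at C6 and C7) | C/C=C(/C)C(=O)O[C@H]1CC[C@]2(O[Si](C)(C)c3ccccc3)CC(=O)C4[C@@H](C)C(=O)OC4[C@]2(C)[C@H]1C | intermediate
19 | (3S,4R,5R,10S,11R)-3-angeloyloxy-10-{[dimethyl(phenyl)silyl]oxy}-8-oxoeremophil-6-en-12-oic acid (formed as its lithium salt) | C/C=C(/C)C(=O)O[C@H]1CC[C@]2(O[Si](C)(C)c3ccccc3)CC(=O)C([C@@H](C)C(=O)O)=C[C@]2(C)[C@H]1C | intermediate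
20 | (3S,4R,5R,10S,11R)-3-angeloyloxy-10-hydroxy-8-oxoeremophil-6-en-12-oic acid | C/C=C(/C)C(=O)O[C@H]1CC[C@]2(O)CC(=O)C([C@@H](C)C(=O)O)=C[C@]2(C)[C@H]1C | target

Total step count: 11. Longest linear sequence: 9 (steps 1–8 and 11).

Steps most likely to fail

Step 11. Several processes could break the cascade:
- The β-branched silyl enol ether may add only slowly to the neopentyl aldehyde.
- A C7 enolate may lose the C6 silyloxy group before ring B has closed.
- The silyl shift may stall for the C6 epimer whose oxygen is trans to the C10 oxygen.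

Fallback (known chemistry, the events are separated): the Mukaiyama stage is worked up and 16 is isolated. LiN(SiMe3)2 at −78 °C followed by a cold AcOH quench stops at bicyclic ketol 17. CSA in MeOH removes the silyl group and closes the lactone to the tricyclic ketol lactone F1. DBU in CH2Cl2 then effects the β-acyloxy ketone elimination. The fallback sets out from 16 and comes back at 20.

Step 10. Hydride may be delivered to C7 (ester-controlled regiochemistry), facial selection on this doubly activated alkene may be poor, or the labile silyl enol ether may hydrolyse during isolation.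

Fallback (reduction and enol ether formation are uncoupled):
- 14 is saponified with LiOH to (E)-2-methyl-4-oxopent-2-enoic acid F2.
- F2 is hydrogenated with Ru(OAc)2(BINAP) of the appropriate handedness, as for α-methyl α,β-unsaturated acids, to (R)-2-methyl-4-oxopentanoic acid F3.
- F3 is esterified with MeI and K2CO3 to methyl (R)-2-methyl-4-oxopentanoate F4.
- F4 is silylated under equilibrating conditions (PhMe2SiCl, NaI, Et3N, MeCN) at the more substituted side.

The fallback sets out from 14 and comes back at 15.

Step 4. Turnover on the tetrasubstituted enone may be slow, 1,2-hydrosilylation may compete, or face selection at C4 may be incomplete.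

Fallback (heterogeneous hydrogenation instead of hydride transfer): 4 is hydrogenated over Pd/C in EtOAc from the face anti to the silyl ether to (3R,4S)-4-[(tert-butyldimethylsilyl)oxy]-2,3-dimethylcyclohexan-1-one F5, whose C5 epimers are without consequence. Me3SiI and HN(SiMe3)2 convert F5 under thermodynamic control into the tetrasubstituted trimethylsilyl enol ether F6, which enters the orthoformate alkylation of step 5. The fallback sets out from 4 and comes back at 6.

Further compounds
F1 | step 11 | (3S,4R,5S,10S,11R)-3-angeloyloxy-10-hydroxy-8-oxoeremophilan-12,6-olide (epimers at C6 and C7) | C/C=C(/C)C(=O)O[C@H]1CC[C@]2(O)CC(=O)C3[C@@H](C)C(=O)OC3[C@]2(C)[C@H]1C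
F2 | step 10 | (E)-2-methyl-4-oxopent-2-enoic acid | OC(=O)/C(C)=C/C(C)=O
F3 | step 10 | (R)-2-methyl-4-oxopentanoic acid | CC(=O)C[C@@H](C)C(=O)O
F4 | step 10 | methyl (R)-2-methyl-4-oxopentanoate | CC(=O)C[C@@H](C)C(=O)OC
F5 | step 4 | (3R,4S)-4-[(tert-butyldimethylsilyl)oxy]-2,3-dimethylcyclohexan-1-one (epimers at C2) | CC(C)(C)[Si](C)(C)O[C@H]1CCC(=O)C(C)[C@H]1C
F6 | step 4 | tert-butyl({(1S,2R)-2,3-dimethyl-4-[(trimethylsilyl)oxy]cyclohex-3-en-1-yl}oxy)dimethylsilane | CC(C)(C)[Si](C)(C)O[C@H]1CCC(O[Si](C)(C)C)=C(C)[C@H]1C
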